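**Strategy.** The tricycle is reduced to a 6/7-fused enone by cutting two bonds at once: C4–CH3 and the cyclobutane bond C6–C7. The handle is the C8 ketone of the bicyclo[3.1.1]heptanone: C4 is β and C7 α to it, and C6 ends the chain C7–C4–C5–C6, so a C7 enolate bearing the new C4 methyl can close cyclobutane C4–C5–C6–C7. Methyl cuprate addition to the C7=C4 enone creates exactly that enolate, which displaces a C6 tosylate with inversion in the same flask, setting C4, C6 and C7. The precursor is bicyclic enone 12: C1 dioxolane, C11 gem-dimethyl, (5R,6S)-tosylate.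

Key step: step 9

Numbering used for all compounds: seven-membered ring C1–C2–C3–C4–C5–C6–C11 (C1 O-angeloyl, C2 O-2-methylbutanoyl, C3 OH, C4 quaternary CH3, C11 gem-dimethyl); cyclobutane C4–C5–C6–C7; ketone bridge C7–C8(=O)–C9–C10(CH3)–C5.

Remark 1 (read from the target SMILES): 2-O and 3-O are cis to each other (both on the C7 side of the seven-membered ring) and trans to 1-O (C5 side), so the diol must come from a syn-dihydroxylation on the face opposite the C1 oxygen. The C10 methyl lies on the C6 side of the ketone bridge, and the 2-methylbutanoyl group is R.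

Remark 2: because C6 is inverted in step 9, the C5/C6 pair must be the syn-aldol pair (H-5 and O-6 cis on the seven-membered ring); the anti pair cannot close the cyclobutane.

Assumption: angelic anhydride and (R)-2-methylbutanoic acid are taken as purchasable.

Step 1
Reactants: 1 isobutyronitrile; 2 3-chloropropanoyl chloride
Product: 3 5-chloro-2,2-dimethyl-3-oxopentanenitrile
Conditions: LDA, THF, −78 °C; inverse addition to 2 (1.2 equiv), THF, −78 °C
Reagents that add atoms: none
Why: C-acylation of the lithiated nitrile by the acid chloride (Claisen-type acylation) is fast at −78 °C, and inverse addition keeps base away from the β-chloro ketone so that HCl is not eliminated; no stereocentre is formed.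

Step 2
Reactants: 3 5-chloro-2,2-dimethyl-3-oxopentanenitrile
Product: 4 2-[2-(2-chloroethyl)-1,3-dioxolan-2-yl]-2-methylpropanenitrile
Conditions: (TMSOCH2)2 (1.5 equiv), TMSOTf (5 mol %), CH2Cl2, −78 → −20 °C
Reagents that add atoms: 1,2-bis(trimethylsilyloxy)ethane (C[Si](C)(C)OCCO[Si](C)(C)C)
Why: silyl-triflate-catalysed ketalisation works on ketones next to a quaternary carbon under cold, non-basic conditions that leave the β-chloride and the nitrile untouched.

Step 3
Reactants: 4 2-[2-(2-chloroethyl)-1,3-dioxolan-2-yl]-2-methylpropanenitrile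
Product: 5 2-[2-(2-iodoethyl)-1,3-dioxolan-2-yl]-2-methylpropanenitrile
Conditions: NaI, acetone, reflux
Reagents that add atoms: sodium iodide ([Na+].[I-])
Why: Finkelstein reaction at an unhindered primary chloride, driven by precipitation of NaCl, supplies the iodide needed for the later samarium Barbier step.

Step 4
Reactants: 5 2-[2-(2-iodoethyl)-1,3-dioxolan-2-yl]-2-methylpropanenitrile
Product: 6 2-[2-(2-iodoethyl)-1,3-dioxolan-2-yl]-2-methylpropanal
Conditions: DIBAL-H (1.2 equiv), toluene, −78 °C; aq. tartaric acid, 0 °C
Reagents that add atoms: water (O)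
Why: DIBAL-H reduces a nitrile on a quaternary carbon only to the N-aluminio imine, which mild aqueous acid hydrolyses to the non-enolisable aldehyde without touching the hindered dioxolane or the primary iodide.

Step 5
Reactants: 7 3-ethoxycyclohex-2-en-1-one
Product: 8 1-ethoxy-3-(trimethylsilyloxy)cyclohexa-1,3-diene
Conditions: LDA, THF, −78 °C; TMSCl, −78 → 0 °C; non-aqueous work-up
Reagents that add atoms: chlorotrimethylsilane (C[Si](C)(C)Cl)
Why: kinetic deprotonation of the vinylogous ester occurs at the α′-CH2 (the future C5), and O-silylation of that cross-conjugated enolate gives the 1-alkoxy-3-silyloxy diene.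

Step 6
Reactants: 6 2-[2-(2-iodoethyl)-1,3-dioxolan-2-yl]-2-methylpropanal; 8 1-ethoxy-3-(trimethylsilyloxy)cyclohexa-1,3-diene
Product: 9 (5S,6S)-syn-aldol trimethylsilyl ether
Conditions: N-tosyl-tryptophan-derived B-butyl-oxazaborolidinone (20 mol %, antipode that shields the Re face of the aldehyde), EtCN, −78 °C; pH 7 buffer
Reagents that add atoms: none
Why: Mukaiyama aldol in which the doubly donor-activated diene terminus C5 attacks the boron-bound, non-enolisable aldehyde through an open transition state, for which cyclic enol silanes give the syn adduct with this catalyst class, so that Si-face attack sets C6 (S) and the syn topology sets C5 (S), the silyl group ending on the new oxygen.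

Step 7
Reactants: 9 (5S,6S)-syn-aldol trimethylsilyl ether
Product: 11 (5R,6S)-6-hydroxy bicyclic enone, via tertiary carbinol 10 (not isolated)
Conditions: SmI2 (2.5 equiv), NiI2 (2 mol %), THF, 0 °C → rt; then 1 M HCl, THF, 0 °C
Reagents that add atoms: water (O)
Why: samarium Barbier reaction in which the alkylsamarium from the primary iodide adds to the C4 carbonyl (7-exo-trig, helped by the gem-dialkyl effect of C11 and the ketal), after which brief acid unmasks the C8 ketone with loss of the tertiary C4 hydroxyl (Stork–Danheiser transposition) and of the silyl ether, leaving C5, C6 and the hindered C1 dioxolane untouched.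

Step 8
Reactants: 11 (5R,6S)-6-hydroxy bicyclic enone
Product: 12 (5R,6S)-6-tosyloxy bicyclic enone
Conditions: TsCl (3 equiv), DMAP (1 equiv), pyridine, 40 °C
Reagents that add atoms: p-toluenesulfonyl chloride (Cc1ccc(cc1)S(=O)(=O)Cl)
Why: O-sulfonylation proceeds with retention at C6 because only the O–H bond reacts, DMAP catalysis overcoming the hindrance of the neopentyl-type alcohol while the weak base leaves the γ-hydrogen at C5 alone.

Step 9
Reactants: 12 (5R,6S)-6-tosyloxy bicyclic enone
Product: 14 tricyclic C8 ketone with C1 dioxolane, via lithium enolate 13 (not isolated)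
Conditions: Me2CuLi (2 equiv), Et2O, −30 → 0 °C; then THF/HMPA (4:1), 0 → 40 °C
Reagents that add atoms: lithium dimethylcuprate ([Li+].C[Cu-]C)
Why: The cuprate transfers methyl to C4, the β-carbon of enone 12, and leaves lithium enolate 13 whose carbanion character sits only at C7; once HMPA is added and the mixture is warmed, C7 attacks C6 from the rear of the C–O bond and expels tosylate (conjugate addition–enolate alkylation cascade). The closest known reaction types are cuprate-triggered Michael-initiated ring closures and the base-mediated closure of bicyclo[3.1.1]heptanones from cyclohexanones that carry a sulfonyloxy-bearing carbon at C4 of the ring. The cyclobutane C4–C5–C6–C7 forms in a 4-(enolexo)-exo-tet mode. C4 is set by axial delivery of methyl anti to the C5–C6 bond (cis-fused enolate, CH3 and H-5 cis), C6 by inversion of the (6S)-tosylate, and C7 by the geometric need to bond on the face that carries the pseudoaxial C6 arm. The step needs C7 regiochemistry and substitution instead of elimination or O-alkylation: the enolate is made by conjugate addition and never by deprotonation, so C9 is not involved; the seven-membered ring allows only rotamers in which the sulfonate is antiperiplanar to C4 or C10 and never to H-5, and C11 has no hydrogen, so E2 is not aligned; O-alkylation would create a bridgehead enol ether. The tosylate itself should be inert to the cuprate because C6 is secondary and flanked by the quaternary C11.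

Step 10
Reactants: 14 tricyclic C8 ketone with C1 dioxolane
Product: 16 tricyclic C9=C10 enone, via C8 silyl enol ether 15 (not isolated)
Conditions: LDA, TMSCl, THF, −78 °C; then Pd(OAc)2 (1.1 equiv), MeCN, rt
Reagents that add atoms: none
Why: Saegusa–Ito oxidation, in which the ketone can enolise only towards C9 because C7 is a cyclobutane bridgehead, and palladation at C9 followed by β-hydride loss from C10 gives the C9=C10 enone.

Step 11
Reactants: 16 tricyclic C9=C10 enone
Product: 17 10-methyl tricyclic ketone
Conditions: Me2CuLi (1.5 equiv), Et2O, −78 → −20 °C; aq. work-up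
Reagents that add atoms: lithium dimethylcuprate ([Li+].C[Cu-]C)
Why: cuprate conjugate addition to the strained bridged enone delivers methyl to C10 from the enone face next to the C6 bridge, whose inward substituent is hydrogen, because the C4 methyl covers the other face, which sets C10 as in the target.

Step 12
Reactants: 17 10-methyl tricyclic ketone
Product: 18 C1,C8-diketone
Conditions: PPTS (0.3 equiv), acetone/H2O (5:1), 60 °C
Reagents that add atoms: water (O)
Why: acid-catalysed hydrolysis of the dioxolane frees the C1 ketone, and neither ketone has an epimerisable α-stereocentre since C7 is a bridgehead and C11 is quaternary.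

Step 13
Reactants: 18 C1,C8-diketone
Product: 19 C1 ketone with C8 dioxolane
Conditions: (TMSOCH2)2 (1.1 equiv), TMSOTf (2 mol %), CH2Cl2, −78 °C
Reagents that add atoms: 1,2-bis(trimethylsilyloxy)ethane (C[Si](C)(C)OCCO[Si](C)(C)C)
Why: kinetically controlled ketalisation takes the C8 carbonyl, which has only CH and CH2 neighbours, and not the C1 carbonyl shielded by the quaternary C11, so the mask is moved from C1 to C8 before the C1 ketone is dehydrogenated.

Step 14
Reactants: 19 C1 ketone with C8 dioxolane
Product: 21 C2=C3 enone with C8 dioxolane, via C1 silyl enol ether 20 (not isolated)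
Conditions: LDA, TMSCl, THF, −78 °C; then Pd(OAc)2 (1.1 equiv), MeCN, rt
Reagents that add atoms: none
Why: Saegusa–Ito oxidation, in which C2 is the only enolisable position of the C1 ketone and β-hydride loss from C3 gives the C2=C3 enone.

Step 15
Reactants: 21 C2=C3 enone with C8 dioxolane
Product: 22 C1 allylic alcohol (1-OH on the C5 side)
Conditions: (S)-2-methyl-CBS-oxazaborolidine (0.3 equiv), catecholborane (1.5 equiv), toluene, −78 °C
Reagents that add atoms: none
Why: CBS reduction in which the carbonyl binds the catalyst boron anti to the quaternary C11 (large group) and syn to the vinylic C2 (small group), so the (S)-catalyst delivers hydride to the face from which O→C11→C2 runs counter-clockwise, giving the required C1 configuration by 1,2-reduction.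

Step 16
Reactants: 22 C1 allylic alcohol (1-OH on the C5 side)
Product: 23 1,2,3-triol with C8 dioxolane
Conditions: OsO4 (5 mol %), NMO (1.5 equiv), acetone/H2O (5:1), rt
Reagents that add atoms: N-methylmorpholine N-oxide (C[N+]1([O-])CCOCC1); water (O)
Why: Upjohn dihydroxylation is a syn addition, and osmium approaches a cyclic allylic alcohol on the face opposite the allylic oxygen, which places both new hydroxyls on the C7 side (cis to each other, trans to 1-OH).

Step 17
Reactants: 23 1,2,3-triol with C8 dioxolane
Product: 24 2,3-O-isopropylidene triol with free 1-OH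
Conditions: 2,2-dimethoxypropane, PPTS, CH2Cl2, rt
Reagents that add atoms: 2,2-dimethoxypropane (COC(C)(C)OC)
Why: under equilibrating acetal exchange the cis-2,3-diol forms the five-membered acetonide far more readily than the trans-1,2 pair, which leaves 1-OH free.

Step 18
Reactants: 24 2,3-O-isopropylidene triol with free 1-OH; 25 angelic anhydride
Product: 26 1-O-angeloyl acetonide
Conditions: LiHMDS (1.1 equiv), THF, −78 °C; then 25 (1.5 equiv), −78 → 0 °C
Reagents that add atoms: none
Why: acylation of the preformed lithium alkoxide by the anhydride should be fast below 0 °C even for a neopentyl-type alcohol and avoids the nucleophilic catalysts and heat that isomerise (Z)-angelates to (E)-tiglates.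

Step 19
Reactants: 26 1-O-angeloyl acetonide
Product: 27 1-O-angeloyl 2,3-diol C8 ketone
Conditions: 1 M HCl, THF, rt
Reagents that add atoms: water (O)
Why: aqueous acid hydrolyses the acetonide and the C8 dioxolane in one operation while the hindered angelate survives, and no stereocentre is touched.

Step 20
Reactants: 27 1-O-angeloyl 2,3-diol C8 ketone; 28 (R)-2-methylbutanoic acid
Product: 29 target CNP0206299.1
Conditions: DCC (1.2 equiv), DMAP (0.1 equiv), CH2Cl2, −10 → 0 °C
Reagents that add atoms: none
Why: Steglich esterification should take place at 2-OH, the only hydroxyl not attached next to a quaternary carbon (3-OH is neopentyl-type), and the α-branched acid is not epimerised under these mild conditions.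

**Compound list** (the SMILES define the configuration)

1 | isobutyronitrile (2-methylpropanenitrile) | CC(C)C#N | starting material
2 | 3-chloropropanoyl chloride | ClCCC(=O)Cl | starting material
3 | 5-chloro-2,2-dimethyl-3-oxopentanenitrile | N#CC(C)(C)C(=O)CCCl | intermediate
4 | 2-[2-(2-chloroethyl)-1,3-dioxolan-2-yl]-2-methylpropanenitrile | N#CC(C)(C)C1(CCCl)OCCO1 | intermediate
5 | 2-[2-(2-iodoethyl)-1,3-dioxolan-2-yl]-2-methylpropanenitrile | N#CC(C)(C)C1(CCI)OCCO1 | intermediate
6 | 2-[2-(2-iodoethyl)-1,3-dioxolan-2-yl]-2-methylpropanal | O=CC(C)(C)C1(CCI)OCCO1 | intermediate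
7 | 3-ethoxycyclohex-2-en-1-one | CCOC1=CC(=O)CCC1 | starting material
8 | 1-ethoxy-3-(trimethylsilyloxy)cyclohexa-1,3-diene | CCOC1=CC(O[Si](C)(C)C)=CCC1 | intermediate
9 | syn-aldol silyl ether, (6S)-3-ethoxy-6-[(1S)-2-[2-(2-iodoethyl)-1,3-dioxolan-2-yl]-2-methyl-1-(trimethylsilyloxy)propyl]cyclohex-2-en-1-one (route numbering 5S,6S) | CCOC1=CC(=O)[C@@H](CC1)[C@H](O[Si](C)(C)C)C(C)(C)C1(CCI)OCCO1 | intermediate
10 | bicyclic tertiary carbinol: 6/7-fused, C4–OH, enol ether C7=C8–OEt, 6-OTMS, C1 dioxolane (cis-fused epimer drawn; C4 configuration is lost in the same step) | CCOC1=C[C@]2(O)CCC3(OCCO3)C(C)(C)[C@@H](O[Si](C)(C)C)[C@@H]2CC1 | intermediate (not isolated)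
11 | (5R,6S)-6-hydroxy bicyclic enone: C8=O, C7=C4, C1 dioxolane, C11 gem-dimethyl (same spatial arrangement as 9; the C5 descriptor changes with the CIP rank of C4) | O=C1C=C2CCC3(OCCO3)C(C)(C)[C@@H](O)[C@@H]2CC1 | intermediate
12 | (5R,6S)-6-tosyloxy bicyclic enone (key-step precursor) | O=C1C=C2CCC3(OCCO3)C(C)(C)[C@@H](OS(=O)(=O)c3ccc(C)cc3)[C@@H]2CC1 | intermediate
13 | lithium C7–C8 enolate of the C4-methylated cis-fused bicycle, 6-OTs retained | [Li]OC1=C[C@]2(C)CCC3(OCCO3)C(C)(C)[C@@H](OS(=O)(=O)c3ccc(C)cc3)[C@@H]2CC1 | intermediate (not isolated)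
14 | tricyclic C8 ketone with C1 dioxolane; C4 methyl points toward the C8–C10 bridge; C10 unsubstituted (key-step product) | C12(OCCO2)CC[C@]3(C)[C@@H]4[C@@H]([C@H]3C(=O)CC4)C1(C)C | intermediate
15 | C8 trimethylsilyl enol ether (C8=C9) of 14 | C12(OCCO2)CC[C@]3(C)[C@@H]4[C@@H]([C@H]3C(O[Si](C)(C)C)=CC4)C1(C)C | intermediate (not isolated)
16 | tricyclic C9=C10 enone with C1 dioxolane | C12(OCCO2)CC[C@]3(C)[C@@H]4[C@@H]([C@H]3C(=O)C=C4)C1(C)C | intermediate
17 | 10-methyl tricyclic C8 ketone with C1 dioxolane (CH3 on the C6 side of the ketone bridge) | C12(OCCO2)CC[C@]3(C)[C@@H]4[C@@H]([C@H]3C(=O)C[C@H]4C)C1(C)C | intermediate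
18 | C1,C8-diketone | O=C1CC[C@]2(C)[C@@H]3[C@@H]([C@H]2C(=O)C[C@H]3C)C1(C)C | intermediate
19 | C1 ketone with C8 dioxolane | O=C1CC[C@]2(C)[C@@H]3[C@@H]([C@H]2C4(OCCO4)C[C@H]3C)C1(C)C | intermediate
20 | C1 trimethylsilyl enol ether (C1=C2) of 19 | C[Si](C)(C)OC1=CC[C@]2(C)[C@@H]3[C@@H]([C@H]2C4(OCCO4)C[C@H]3C)C1(C)C | intermediate (not isolated)
21 | C2=C3 enone (C1 ketone) with C8 dioxolane | O=C1C=C[C@]2(C)[C@@H]3[C@@H]([C@H]2C4(OCCO4)C[C@H]3C)C1(C)C | intermediate
22 | C1 allylic alcohol, 1-OH on the C5 side of the seven-membered ring, C8 dioxolane | O[C@@H]1C=C[C@]2(C)[C@@H]3[C@@H]([C@H]2C4(OCCO4)C[C@H]3C)C1(C)C | intermediate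
23 | 1,2,3-triol: 2-OH and 3-OH on the C7 side (cis), 1-OH on the C5 side, C8 dioxolane | O[C@@H]1[C@@H](O)[C@@H](O)[C@]2(C)[C@@H]3[C@@H]([C@H]2C4(OCCO4)C[C@H]3C)C1(C)C | intermediate
24 | 2,3-O-isopropylidene derivative of 23, 1-OH free | O[C@@H]1[C@H]5OC(C)(C)O[C@H]5[C@]2(C)[C@@H]3[C@@H]([C@H]2C4(OCCO4)C[C@H]3C)C1(C)C | intermediate
25 | angelic anhydride, (Z)-2-methylbut-2-enoic anhydride | C/C=C(/C)C(=O)OC(=O)/C(C)=C\C | starting material
26 | 1-O-angeloyl derivative of 24 | C/C=C(/C)C(=O)O[C@@H]1[C@H]5OC(C)(C)O[C@H]5[C@]2(C)[C@@H]3[C@@H]([C@H]2C4(OCCO4)C[C@H]3C)C1(C)C | intermediate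
27 | 1-O-angeloyl 2,3-diol with free C8 ketone | C/C=C(/C)C(=O)O[C@@H]1[C@@H](O)[C@@H](O)[C@]2(C)[C@@H]3[C@@H]([C@H]2C(=O)C[C@H]3C)C1(C)C | intermediate
28 | (R)-2-methylbutanoic acid | OC(=O)[C@H](C)CC | starting material
29 | CNP0206299.1: 1-O-angeloyl, 2-O-[(R)-2-methylbutanoyl], 3-OH tricyclic C8 ketone | C/C=C(/C)C(=O)O[C@@H]1[C@@H](OC(=O)[C@H](C)CC)[C@@H](O)[C@]2(C)[C@@H]3[C@@H]([C@H]2C(=O)C[C@H]3C)C1(C)C | target

Total steps: 20. Longest linear sequence: 19 (1 → 29 through steps 1–4 and 6–20; step 5 is the only off-line step).

**Steps most likely to fail**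

Step 9. The alkylation half of the cascade may stall, because C6 is a neopentyl-type secondary centre, so that the enolate is quenched or scrambled by proton transfer before the ring closes. Fallback: the two events are separated. From 12, Me2CuLi with TMSCl (THF, −78 °C) should give the C8 trimethylsilyl enol ether of the C4-methylated bicyclic tosylate F1, which is isolated. MeLi in THF/HMPA (0 → 50 °C) then releases the same C7 lithium enolate free of copper salts, and it should close to 14, where the route is rejoined.

Step 6. The catalytic aldol may show poor enantiofacial control or give the anti adduct, which cannot cyclise in step 9. Fallback: diastereocontrol and enantiopurity are uncoupled. The lithium enolate of 7 (LDA) is transmetallated with ClTi(OiPr)3 and added to 6, relying on the syn preference of triisopropoxytitanium enolates of cyclic ketones, and quenched with TMSCl to give racemic silyl ether. Preparative chromatography on a chiral stationary phase then separates 9, which rejoins the route, from its mirror image ent-9 F2.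

Step 7. The seven-membered Barbier closure may lose to simple reduction of the iodide or to electron transfer to the enone system. Fallback by ring-closing metathesis: from chloride 4, KOtBu elimination gives 2-methyl-2-(2-vinyl-1,3-dioxolan-2-yl)propanenitrile F3, and DIBAL-H as in step 4 gives the aldehyde 2-methyl-2-(2-vinyl-1,3-dioxolan-2-yl)propanal F4. Aldol with 8 as in step 6 gives the vinyl analogue of silyl ether 9 F5. Vinylmagnesium bromide/CeCl3 followed by aqueous HCl (Stork–Danheiser transposition) gives the 3-vinylcyclohexenone carbinol F6. A second-generation ruthenium benzylidene carbene catalyst closes the seven-membered ring to the bicyclic C2=C3 dienone F7, and hydrogenation over RhCl(PPh3)3, which should reduce only the disubstituted C2=C3 bond, returns to 11.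

**Further compounds**

F1 | step 9 | C8 trimethylsilyl enol ether of the C4-methylated bicyclic tosylate | C[Si](C)(C)OC1=C[C@]2(C)CCC3(OCCO3)C(C)(C)[C@@H](OS(=O)(=O)c3ccc(C)cc3)[C@@H]2CC1
F2 | step 6 | ent-9 (mirror image of silyl ether 9) | CCOC1=CC(=O)[C@H](CC1)[C@@H](O[Si](C)(C)C)C(C)(C)C1(CCI)OCCO1
F3 | step 7 | 2-methyl-2-(2-vinyl-1,3-dioxolan-2-yl)propanenitrile | N#CC(C)(C)C1(C=C)OCCO1
F4 | step 7 | 2-methyl-2-(2-vinyl-1,3-dioxolan-2-yl)propanal | O=CC(C)(C)C1(C=C)OCCO1
F5 | step 7 | vinyl analogue of silyl ether 9 | CCOC1=CC(=O)[C@@H](CC1)[C@H](O[Si](C)(C)C)C(C)(C)C1(C=C)OCCO1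
F6 | step 7 | 3-vinylcyclohexenone carbinol (4-substituted 3-vinylcyclohex-2-enone with free 6-OH and vinyl ketal) | O=C1C=C(C=C)[C@@H](CC1)[C@H](O)C(C)(C)C1(C=C)OCCO1
F7 | step 7 | bicyclic C2=C3 dienone with 6-OH and C1 dioxolane | O=C1C=C2C=CC3(OCCO3)C(C)(C)[C@@H](O)[C@@H]2CC1
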